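Labdane numbering is used: ring A = C1–C5 and C10, ring B = C5–C10, C19 = the CH2O carbon on C4, C17 = the methylene carbon on C8, C11–C16 = side chain. The target is ent-labda-8(17),13(16),14-trien-19-yl (Z)-4-hydroxycinnamate.
Cuts, in retrosynthetic order: the Z C=C of the cinnamate and the ester C–O; C12–C13; C8=C17; C9–C11; C4–C18; C1–C2 (ring A); C3–C4; C10–C1.
Forward: ring B is made first by an amine-catalysed Michael/aldol annulation, C10 is made quaternary by 1,4-addition, ring A is closed across C1–C2, then C4, C9, C8, the diene and the ester follow.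
Enabling feature: ring A carries nothing on C1, C2 and C3 and is flanked by the two quaternary carbons C10 and C4. A vinyl group on C10 and an allyl group on the ester α-carbon C4 can therefore be joined as a plain CH=CH unit, and C4 needs no defined configuration until after closure.
Stereochemistry: C5 from the organocatalytic Michael step; C10 by 1,4-addition anti to the C5 substituent; C4 by equatorial methylation of the ring A ester enolate, anti to the axial C10 methyl; C9 by equilibration next to the C8 ketone; the Z olefin by a diaryl phosphonoacetate olefination.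
Key step: step 6

Remark: compounds 8, 9 and 10 are carried as mixtures of C4 epimers, because C4 is enolised again in step 8. Compounds 1, 2, 17, 20 and 22 are taken as commercial.

Step 1
Reactants: 1 methyl 4-oxobutanoate; 2 methyl vinyl ketone
Product: 4 methyl 2-[(1R)-4-oxocyclohex-2-en-1-yl]acetate, via keto aldehyde 3 (not isolated)
Conditions: (R)-2-[methoxy(diphenyl)methyl]pyrrolidine (5 mol %), ethyl 3,4-dihydroxybenzoate (20 mol %), neat, 4 °C; then TsOH·H2O (10 mol %), toluene, 60 °C
Reagents that add atoms: none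
Why: Enamine-catalysed Michael addition of the aldehyde to the enone followed by intramolecular aldol condensation (organocatalytic Robinson-type annulation) should give the 4-substituted cyclohexenone, the diarylmethyl ether group of the (R)-catalyst shielding one face of the E-enamine so that the future C5 is formed with R configuration.

Step 2
Reactants: 4 methyl 2-[(1R)-4-oxocyclohex-2-en-1-yl]acetate
Product: 5 methyl 2-[(1R,2R)-2-methyl-4-(trimethylsilyloxy)cyclohex-3-en-1-yl]acetate
Conditions: MeMgBr, CuBr·SMe2 (5 mol %), Me3SiCl, HMPA, THF, −78 °C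
Reagents that add atoms: methylmagnesium bromide, C[Mg]Br; chlorotrimethylsilane, C[Si](C)(C)Cl
Why: Copper-catalysed, silyl chloride-accelerated conjugate addition of a Grignard reagent with O-silylation of the enolate puts the future C10 methyl on the β-carbon; it enters anti to the C5 substituent, but this centre becomes planar again in step 3.

Step 3
Reactants: 5 methyl 2-[(1R,2R)-2-methyl-4-(trimethylsilyloxy)cyclohex-3-en-1-yl]acetate
Product: 6 methyl 2-[(1R)-2-methyl-4-oxocyclohex-2-en-1-yl]acetate
Conditions: Pd(OAc)2 (10 mol %), O2 (1 atm), DMSO, 25 °C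
Reagents that add atoms: none
Why: Saegusa–Ito oxidation (palladation of the silyl enol ether at C9, then β-hydride elimination of the C10 hydrogen) should restore the enone with the methyl group now on the β-carbon, leaving C5 untouched.

Step 4
Reactants: 6 methyl 2-[(1R)-2-methyl-4-oxocyclohex-2-en-1-yl]acetate
Product: 7 methyl 2-[(1R,2R)-2-ethenyl-2-methyl-4-(triethylsilyloxy)cyclohex-3-en-1-yl]acetate
Conditions: CH2=CHMgBr, CuBr·SMe2 (10 mol %), Et3SiCl, HMPA, THF, −78 to −40 °C; Et3N quench
Reagents that add atoms: vinylmagnesium bromide, C=C[Mg]Br; chlorotriethylsilane, CC[Si](CC)(CC)Cl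
Why: Silyl-accelerated copper-catalysed 1,4-addition creates the quaternary C10; the C5 side chain is pushed pseudo-axial by allylic strain with the C10 methyl, so the vinyl group (future C1) adds to the opposite face and ends trans to it, and the enolate is stored regiospecifically as the C8–C9 triethylsilyl enol ether.

Step 5
Reactants: 7 methyl 2-[(1R,2R)-2-ethenyl-2-methyl-4-(triethylsilyloxy)cyclohex-3-en-1-yl]acetate
Product: 8 methyl 2-[(1R,2R)-2-ethenyl-2-methyl-4-(triethylsilyloxy)cyclohex-3-en-1-yl]pent-4-enoate (both epimers at C2 of the pentenoate, the future C4)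
Conditions: LiN(iPr)2, THF, −78 °C; allyl bromide, DMPU, −78 to −20 °C
Reagents that add atoms: allyl bromide, C=CCBr
Why: Ester enolate alkylation attaches C3 and C2 to C4 while the ketone stays masked as the silyl enol ether, which is inert to the amide base.

Step 6
Reactants: 8 methyl 2-[(1R,2R)-2-ethenyl-2-methyl-4-(triethylsilyloxy)cyclohex-3-en-1-yl]pent-4-enoate
Product: 9 methyl (4aR,8aR)-4a-methyl-6-(triethylsilyloxy)-1,2,4a,7,8,8a-hexahydronaphthalene-1-carboxylate (both C1 epimers)
Conditions: second-generation Grubbs catalyst RuCl2(=CHPh)(PCy3)(H2IMes) (5 mol %), CH2Cl2 (0.005 M), 40 °C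
Reagents that add atoms: none
Why: Ring-closing olefin metathesis: the ruthenium alkylidene first exchanges onto the unhindered allyl terminus on C4, then adds to the neopentyl vinyl group on C10 to give a ruthenacyclobutane that collapses with loss of ethene and formation of the C1=C2 bond. The closest known reaction type is the ring-closing metathesis of 1,7-dienes to cyclohexenes, including closures onto vinyl groups on quaternary carbons. Ring A is closed as a six-membered carbocycle across C1–C2; its trans fusion to ring B is not created here but follows from the vinyl group on C10 and the C4 arm on C5 being trans and both pseudo-equatorial on ring B, so that they lie gauche and bridge without strain. No stereocentre is formed; C5 and C10 were set in steps 1 and 4, and the two C4 epimers of 8 both cyclise and converge in step 8. The step needs the catalyst to ignore the trisubstituted silyl enol ether and to cyclise instead of oligomerising: the enol ether is electron-rich, hindered and could only react by forming a bridged ring, the vinyl group on quaternary C10 does not homodimerise, and high dilution with escape of ethene pulls the diene into the ring.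

Step 7
Reactants: 9 methyl (4aR,8aR)-4a-methyl-6-(triethylsilyloxy)-1,2,4a,7,8,8a-hexahydronaphthalene-1-carboxylate
Product: 10 methyl (4aR,8aR)-4a-methyl-6-(triethylsilyloxy)-1,2,3,4,4a,7,8,8a-octahydronaphthalene-1-carboxylate (both C1 epimers)
Conditions: H2 (1 atm), RhCl(PPh3)3 (5 mol %), benzene, 25 °C
Reagents that add atoms: none
Why: Homogeneous hydrogenation with Wilkinson's catalyst should reduce the cis-disubstituted C1=C2 olefin and leave the trisubstituted silyl enol ether, so ring A is saturated before the other olefins of the target are introduced.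

Step 8
Reactants: 10 methyl (4aR,8aR)-4a-methyl-6-(triethylsilyloxy)-1,2,3,4,4a,7,8,8a-octahydronaphthalene-1-carboxylate
Product: 11 methyl (1R,4aR,8aS)-1,4a-dimethyl-6-(triethylsilyloxy)-1,2,3,4,4a,7,8,8a-octahydronaphthalene-1-carboxylate
Conditions: LiN(iPr)2, THF, −78 to 0 °C; MeI, DMPU, −78 to 0 °C
Reagents that add atoms: iodomethane, CI
Why: Alkylation of the exocyclic ester enolate at C4 of the trans-fused bicycle: axial approach is blocked by the 1,3-diaxial C10 methyl, so methyl iodide should enter equatorially and leave the ester axial and cis to the C10 methyl (the C19 position), as known for C4 ester enolates of trans-decalins with an angular methyl group.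

Step 9
Reactants: 11 methyl (1R,4aR,8aS)-1,4a-dimethyl-6-(triethylsilyloxy)-1,2,3,4,4a,7,8,8a-octahydronaphthalene-1-carboxylate
Product: 13 methyl (1R,4aR,5S,8aS)-5-(2-tert-butoxy-2-oxoethyl)-1,4a-dimethyl-6-oxodecahydronaphthalene-1-carboxylate, via axial C9 epimer 12 (not isolated)
Conditions: BnMe3NF, BrCH2CO2tBu, 4 Å molecular sieves, THF, 0 to 25 °C; then NaOMe (0.2 equiv), MeOH, 25 °C
Reagents that add atoms: tert-butyl bromoacetate, CC(C)(C)OC(=O)CBr
Why: Fluoride cleavage of the silyl enol ether gives the C8/C9 ammonium enolate regiospecifically for alkylation at C9 (regiospecific enolate alkylation); kinetic axial attack anti to the C10 methyl gives 12, and base equilibration next to the C8 ketone moves the side chain to the equatorial position, cis to the C10 methyl.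

Step 10
Reactants: 13 methyl (1R,4aR,5S,8aS)-5-(2-tert-butoxy-2-oxoethyl)-1,4a-dimethyl-6-oxodecahydronaphthalene-1-carboxylate
Product: 14 methyl (1R,4aS,5R,8aS)-5-(2-tert-butoxy-2-oxoethyl)-1,4a-dimethyl-6-methylidenedecahydronaphthalene-1-carboxylate
Conditions: Ph3PCH3Br, KOtBu, toluene, 90 °C
Reagents that add atoms: methyltriphenylphosphonium bromide, C[P+](c1ccccc1)(c1ccccc1)c1ccccc1.[Br-]
Why: Wittig methylenation of the C8 ketone is the standard entry to the 8(17)-methylene group of labdanes; the two hindered esters should not react with the non-stabilised ylide, and C9 stays equatorial under the basic conditions.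

Step 11
Reactants: 14 methyl (1R,4aS,5R,8aS)-5-(2-tert-butoxy-2-oxoethyl)-1,4a-dimethyl-6-methylidenedecahydronaphthalene-1-carboxylate
Product: 15 2-[(1R,4aS,5R,8aS)-5-(hydroxymethyl)-5,8a-dimethyl-2-methylidenedecahydronaphthalen-1-yl]ethan-1-ol
Conditions: LiAlH4, THF, 0 °C to reflux
Reagents that add atoms: none
Why: Hydride reduction of both esters gives the C12 and C19 primary alcohols and does not touch the olefin.

Step 12
Reactants: 15 2-[(1R,4aS,5R,8aS)-5-(hydroxymethyl)-5,8a-dimethyl-2-methylidenedecahydronaphthalen-1-yl]ethan-1-ol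
Product: 16 [(1R,4aS,5R,8aS)-5-(2-iodoethyl)-1,4a-dimethyl-6-methylidenedecahydronaphthalen-1-yl]methanol
Conditions: I2 (1.05 equiv), PPh3, imidazole, CH2Cl2, 0 °C
Reagents that add atoms: iodine, II
Why: Appel iodination should discriminate the unhindered C12 hydroxyl from the neopentyl, axial C19 hydroxyl, whose phosphonium intermediate cannot be displaced at a useful rate.

Step 13
Reactants: 16 [(1R,4aS,5R,8aS)-5-(2-iodoethyl)-1,4a-dimethyl-6-methylidenedecahydronaphthalen-1-yl]methanol; 17 chloroprene (2-chlorobuta-1,3-diene)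
Product: 19 [(1R,4aS,5R,8aS)-1,4a-dimethyl-6-methylidene-5-(3-methylidenepent-4-en-1-yl)decahydronaphthalen-1-yl]methanol (ent-labda-8(17),13(16),14-trien-19-ol), via dienyl Grignard reagent 18 (not isolated)
Conditions: 17, Mg, ZnCl2 (2 mol %), THF, reflux, giving 18 (3 equiv); then 16, Li2CuCl4 (5 mol %), THF, 0 to 25 °C; aqueous NH4Cl
Reagents that add atoms: none
Why: Copper-catalysed cross-coupling of a primary alkyl iodide with buta-1,3-dien-2-ylmagnesium chloride is an established route to 2-alkylbuta-1,3-dienes of the myrcene type; the first equivalent of 18 only deprotonates the C19 hydroxyl.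

Step 14
Reactants: 19 [(1R,4aS,5R,8aS)-1,4a-dimethyl-6-methylidene-5-(3-methylidenepent-4-en-1-yl)decahydronaphthalen-1-yl]methanol; 20 2-(diphenoxyphosphoryl)acetic acid
Product: 21 [(1R,4aS,5R,8aS)-1,4a-dimethyl-6-methylidene-5-(3-methylidenepent-4-en-1-yl)decahydronaphthalen-1-yl]methyl 2-(diphenoxyphosphoryl)acetate
Conditions: DCC, DMAP (cat.), CH2Cl2, 0 to 25 °C
Reagents that add atoms: none
Why: Carbodiimide (Steglich) esterification of a phosphonoacetic acid proceeds through a highly reactive acylating species and should therefore acylate the neopentyl C19 hydroxyl under neutral conditions that spare the diene.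

Step 15
Reactants: 21 [(1R,4aS,5R,8aS)-1,4a-dimethyl-6-methylidene-5-(3-methylidenepent-4-en-1-yl)decahydronaphthalen-1-yl]methyl 2-(diphenoxyphosphoryl)acetate; 22 4-[(tert-butyldimethylsilyl)oxy]benzaldehyde
Product: 23 [(1R,4aS,5R,8aS)-1,4a-dimethyl-6-methylidene-5-(3-methylidenepent-4-en-1-yl)decahydronaphthalen-1-yl]methyl (2Z)-3-{4-[(tert-butyldimethylsilyl)oxy]phenyl}prop-2-enoate
Conditions: NaH, THF, −78 to 0 °C
Reagents that add atoms: none
Why: Horner–Wadsworth–Emmons olefination with a diaryl phosphonoacetate: the electron-poor aryloxy groups make elimination from the first-formed adduct fast, so the (Z)-cinnamate should form under kinetic control.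

Step 16
Reactants: 23 [(1R,4aS,5R,8aS)-1,4a-dimethyl-6-methylidene-5-(3-methylidenepent-4-en-1-yl)decahydronaphthalen-1-yl]methyl (2Z)-3-{4-[(tert-butyldimethylsilyl)oxy]phenyl}prop-2-enoate
Product: 24 [(1R,4aS,5R,8aS)-1,4a-dimethyl-6-methylidene-5-(3-methylidenepent-4-en-1-yl)decahydronaphthalen-1-yl]methyl (2Z)-3-(4-hydroxyphenyl)prop-2-enoate (CNP0131099.2)
Conditions: Bu4NF, AcOH (1:1), THF, 0 °C, in the dark
Reagents that add atoms: none
Why: Buffered fluoride cleavage of the aryl silyl ether keeps the phenoxide concentration low, so neither acyl transfer nor Z-to-E isomerisation of the cinnamate should occur.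

Compound list
1 | methyl 4-oxobutanoate | COC(=O)CCC=O | starting material
2 | methyl vinyl ketone (but-3-en-2-one) | CC(=O)C=C | starting material
3 | methyl (3R)-3-formyl-6-oxoheptanoate | O=C[C@@H](CC(=O)OC)CCC(C)=O | intermediate
4 | methyl 2-[(1R)-4-oxocyclohex-2-en-1-yl]acetate | O=C1CC[C@H](CC(=O)OC)C=C1 | intermediate
5 | methyl 2-[(1R,2R)-2-methyl-4-(trimethylsilyloxy)cyclohex-3-en-1-yl]acetate | C[Si](C)(C)OC1=C[C@H](C)[C@@H](CC(=O)OC)CC1 | intermediate
6 | methyl 2-[(1R)-2-methyl-4-oxocyclohex-2-en-1-yl]acetate | O=C1C=C(C)[C@@H](CC(=O)OC)CC1 | intermediate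
7 | methyl 2-[(1R,2R)-2-ethenyl-2-methyl-4-(triethylsilyloxy)cyclohex-3-en-1-yl]acetate | CC[Si](CC)(CC)OC1=C[C@](C)(C=C)[C@@H](CC(=O)OC)CC1 | intermediate
8 | methyl 2-[(1R,2R)-2-ethenyl-2-methyl-4-(triethylsilyloxy)cyclohex-3-en-1-yl]pent-4-enoate, both epimers at C2 of the pentenoate | CC[Si](CC)(CC)OC1=C[C@](C)(C=C)[C@@H](C(CC=C)C(=O)OC)CC1 | intermediate
9 | methyl (4aR,8aR)-4a-methyl-6-(triethylsilyloxy)-1,2,4a,7,8,8a-hexahydronaphthalene-1-carboxylate, both C1 epimers | CC[Si](CC)(CC)OC1=C[C@]2(C)C=CCC(C(=O)OC)[C@H]2CC1 | intermediate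
10 | methyl (4aR,8aR)-4a-methyl-6-(triethylsilyloxy)-1,2,3,4,4a,7,8,8a-octahydronaphthalene-1-carboxylate, both C1 epimers | CC[Si](CC)(CC)OC1=C[C@]2(C)CCCC(C(=O)OC)[C@H]2CC1 | intermediate
11 | methyl (1R,4aR,8aS)-1,4a-dimethyl-6-(triethylsilyloxy)-1,2,3,4,4a,7,8,8a-octahydronaphthalene-1-carboxylate | CC[Si](CC)(CC)OC1=C[C@]2(C)CCC[C@@](C)(C(=O)OC)[C@H]2CC1 | intermediate
12 | methyl (1R,4aR,5R,8aS)-5-(2-tert-butoxy-2-oxoethyl)-1,4a-dimethyl-6-oxodecahydronaphthalene-1-carboxylate (side chain axial) | CC(C)(C)OC(=O)C[C@H]1C(=O)CC[C@@H]2[C@](C)(C(=O)OC)CCC[C@@]12C | intermediate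
13 | methyl (1R,4aR,5S,8aS)-5-(2-tert-butoxy-2-oxoethyl)-1,4a-dimethyl-6-oxodecahydronaphthalene-1-carboxylate (side chain equatorial) | CC(C)(C)OC(=O)C[C@@H]1C(=O)CC[C@@H]2[C@](C)(C(=O)OC)CCC[C@@]12C | intermediate
14 | methyl (1R,4aS,5R,8aS)-5-(2-tert-butoxy-2-oxoethyl)-1,4a-dimethyl-6-methylidenedecahydronaphthalene-1-carboxylate | CC(C)(C)OC(=O)C[C@@H]1C(=C)CC[C@@H]2[C@](C)(C(=O)OC)CCC[C@@]12C | intermediate
15 | 2-[(1R,4aS,5R,8aS)-5-(hydroxymethyl)-5,8a-dimethyl-2-methylidenedecahydronaphthalen-1-yl]ethan-1-ol | OCC[C@@H]1C(=C)CC[C@@H]2[C@](C)(CO)CCC[C@@]12C | intermediate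
16 | [(1R,4aS,5R,8aS)-5-(2-iodoethyl)-1,4a-dimethyl-6-methylidenedecahydronaphthalen-1-yl]methanol | ICC[C@@H]1C(=C)CC[C@@H]2[C@](C)(CO)CCC[C@@]12C | intermediate
17 | chloroprene (2-chlorobuta-1,3-diene) | C=CC(Cl)=C | starting material
18 | buta-1,3-dien-2-ylmagnesium chloride | C=CC(=C)[Mg]Cl | intermediate
19 | [(1R,4aS,5R,8aS)-1,4a-dimethyl-6-methylidene-5-(3-methylidenepent-4-en-1-yl)decahydronaphthalen-1-yl]methanol | C=CC(=C)CC[C@@H]1C(=C)CC[C@@H]2[C@](C)(CO)CCC[C@@]12C | intermediate
20 | 2-(diphenoxyphosphoryl)acetic acid | OC(=O)CP(=O)(Oc1ccccc1)Oc1ccccc1 | starting material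
21 | [(1R,4aS,5R,8aS)-1,4a-dimethyl-6-methylidene-5-(3-methylidenepent-4-en-1-yl)decahydronaphthalen-1-yl]methyl 2-(diphenoxyphosphoryl)acetate | C=CC(=C)CC[C@@H]1C(=C)CC[C@@H]2[C@](C)(COC(=O)CP(=O)(Oc3ccccc3)Oc3ccccc3)CCC[C@@]12C | intermediate
22 | 4-[(tert-butyldimethylsilyl)oxy]benzaldehyde | O=Cc1ccc(O[Si](C)(C)C(C)(C)C)cc1 | starting material
23 | [(1R,4aS,5R,8aS)-1,4a-dimethyl-6-methylidene-5-(3-methylidenepent-4-en-1-yl)decahydronaphthalen-1-yl]methyl (2Z)-3-{4-[(tert-butyldimethylsilyl)oxy]phenyl}prop-2-enoate | C=CC(=C)CC[C@@H]1C(=C)CC[C@@H]2[C@](C)(COC(=O)/C=C\c3ccc(O[Si](C)(C)C(C)(C)C)cc3)CCC[C@@]12C | intermediate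
24 | [(1R,4aS,5R,8aS)-1,4a-dimethyl-6-methylidene-5-(3-methylidenepent-4-en-1-yl)decahydronaphthalen-1-yl]methyl (2Z)-3-(4-hydroxyphenyl)prop-2-enoate | C=CC(=C)CC[C@@H]1C(=C)CC[C@@H]2[C@](C)(COC(=O)/C=C\c3ccc(O)cc3)CCC[C@@]12C | target

Total step count: 16. Longest linear sequence: 16 steps (from 1 and 2 to 24).

Steps most likely to fail

Step 9. The fluoride-generated enolate may exchange protons with the product ketone, which would lose the regiochemistry (alkylation at C7, dialkylation), or it may simply be protonated instead of alkylating the neopentyl C9. The fallback makes the C9–C11 bond by a Lewis acid aldol reaction instead of an SN2 alkylation. It sets out from 11: TiCl4-mediated Mukaiyama addition to ethyl glyoxylate (CH2Cl2, −78 °C) should give methyl (1R,4aR,8aS)-5-(2-ethoxy-1-hydroxy-2-oxoethyl)-1,4a-dimethyl-6-oxodecahydronaphthalene-1-carboxylate F1. MsCl/Et3N followed by DBU dehydrates it to methyl (1R,4aR,8aS)-5-(2-ethoxy-2-oxoethylidene)-1,4a-dimethyl-6-oxodecahydronaphthalene-1-carboxylate F2. Zn/AcOH reduces the olefin of this ene-1,4-dicarbonyl unit, and DBU equilibration at C9 gives methyl (1R,4aR,5S,8aS)-5-(2-ethoxy-2-oxoethyl)-1,4a-dimethyl-6-oxodecahydronaphthalene-1-carboxylate F3. Wittig methylenation gives methyl (1R,4aS,5R,8aS)-5-(2-ethoxy-2-oxoethyl)-1,4a-dimethyl-6-methylidenedecahydronaphthalene-1-carboxylate F4, and LiAlH4 reduction comes back to the route at diol 15.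

Step 4. Transfer of the vinyl group to the β,β-disubstituted enone next to the branched C5 may stall (recovered enone, 1,2-addition), or the facial selectivity may erode. The fallback uses a slimmer sp nucleophile and a Lewis acid-driven addition, then adjusts the oxidation level. It sets out from 6: Et3SiOTf-promoted conjugate addition of [(trimethylsilyl)ethynyl]zinc bromide should give the silyl enol ether methyl 2-[(1R,2R)-2-methyl-4-(triethylsilyloxy)-2-[2-(trimethylsilyl)ethynyl]cyclohex-3-en-1-yl]acetate F5 directly. AgNO3-catalysed removal of the alkynyl silyl group gives methyl 2-[(1R,2R)-2-ethynyl-2-methyl-4-(triethylsilyloxy)cyclohex-3-en-1-yl]acetate F6. Semihydrogenation over Lindlar catalyst (Pd on CaCO3, Pb(OAc)2, quinoline, H2) comes back to the route at 7.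

Step 13. Halogen–metal exchange, elimination or homocoupling may outrun the cross-coupling, and the dienyl Grignard reagent may polymerise. The fallback builds the diene by enyne metathesis instead of an sp3–sp2 coupling. It sets out from 16: displacement with lithium acetylide–ethylenediamine complex in DMSO should give [(1R,4aS,5R,8aS)-5-(but-3-yn-1-yl)-1,4a-dimethyl-6-methylidenedecahydronaphthalen-1-yl]methanol F7. Cross enyne metathesis of the terminal alkyne with ethene (1 atm, second-generation Grubbs catalyst, CH2Cl2, 40 °C) comes back to the route at 19.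

Further compounds
F1 | step 9 | methyl (1R,4aR,8aS)-5-(2-ethoxy-1-hydroxy-2-oxoethyl)-1,4a-dimethyl-6-oxodecahydronaphthalene-1-carboxylate (mixture at C5 and at the carbinol carbon) | CCOC(=O)C(O)C1C(=O)CC[C@@H]2[C@](C)(C(=O)OC)CCC[C@@]12C
F2 | step 9 | methyl (1R,4aR,8aS)-5-(2-ethoxy-2-oxoethylidene)-1,4a-dimethyl-6-oxodecahydronaphthalene-1-carboxylate | CCOC(=O)C=C1C(=O)CC[C@@H]2[C@](C)(C(=O)OC)CCC[C@@]12C
F3 | step 9 | methyl (1R,4aR,5S,8aS)-5-(2-ethoxy-2-oxoethyl)-1,4a-dimethyl-6-oxodecahydronaphthalene-1-carboxylate | CCOC(=O)C[C@@H]1C(=O)CC[C@@H]2[C@](C)(C(=O)OC)CCC[C@@]12C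
F4 | step 9 | methyl (1R,4aS,5R,8aS)-5-(2-ethoxy-2-oxoethyl)-1,4a-dimethyl-6-methylidenedecahydronaphthalene-1-carboxylate | CCOC(=O)C[C@@H]1C(=C)CC[C@@H]2[C@](C)(C(=O)OC)CCC[C@@]12C
F5 | step 4 | methyl 2-[(1R,2R)-2-methyl-4-(triethylsilyloxy)-2-[2-(trimethylsilyl)ethynyl]cyclohex-3-en-1-yl]acetate | CC[Si](CC)(CC)OC1=C[C@](C)(C#C[Si](C)(C)C)[C@@H](CC(=O)OC)CC1
F6 | step 4 | methyl 2-[(1R,2R)-2-ethynyl-2-methyl-4-(triethylsilyloxy)cyclohex-3-en-1-yl]acetate | CC[Si](CC)(CC)OC1=C[C@](C)(C#C)[C@@H](CC(=O)OC)CC1
F7 | step 13 | [(1R,4aS,5R,8aS)-5-(but-3-yn-1-yl)-1,4a-dimethyl-6-methylidenedecahydronaphthalen-1-yl]methanol | C#CCC[C@@H]1C(=C)CC[C@@H]2[C@](C)(CO)CCC[C@@]12C
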